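Atoms are numbered as in ent-kaurane. Late cuts: the C11 and C15 alcohols go back to ketones, C11 goes further back to a nitro group, and C17 is removed (Mannich methylenation).
Main cut: δ-lactone ring B is opened at C20–O and C8–C9 at once. This is possible because O–C7–C8 is the C,O-bis-nucleophile of a β-keto acid (C15 oxygen on ring D), while C9 and C20 flank quaternary C10 and C9 is vicinal to oxygenated C11. C9=C11(NO2) plus C20–I is therefore a three-carbon bis-electrophile, and the (3+3) sum of the two units is ring B. C9 and C8 are already tied through C11–C12–C13–C14, so the same C–C bond also closes ring C and the bicyclo[3.2.1]octane.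
The seco compound is cut at C9=C11 (Henry reaction) into the ring A iodo aldehyde 10 and the ring D nitro keto ester 19. C9 and C20 of 10 come from a temporary spiro-cyclopropane (C9–C10–C20) whose C9–C20 bond is cleaved by iodonium.
Forward order: ring A is bought; γ-lactone (steps 1 to 4); C10 (steps 5 and 6); ring D (step 8); union (step 11); rings C and B together (step 13); C17, C15 and C11 (steps 14 to 17).
Stereochemistry: C4 by ligand-controlled conjugate addition; C5 by the cis-lactone constraint; C10 by convex-face cyclopropanation; C13 by the aminocatalyst; C8 from C13 through the tether; C9 from the (E)-nitroalkene geometry; C15 by exo hydride attack; C11 by hydride delivered from the C15 hydroxyl.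

Key step: step 13

Remark: centres written without configuration in a SMILES are mixtures of epimers that are fixed or erased later. These are C5 in 3, C6 in 7, C9 in 9, C8 before step 13, C12 in 17, C9 and C11 in 20 and 21, C11 in 23 to 28, and C16 in 26.

Step 1
Reactants: 1 methyl 3-oxocyclohex-1-ene-1-carboxylate
Product: 4 (3aS,7aR)-7a-methylhexahydro-2-benzofuran-1,4-dione (cis-fused keto lactone; C19 is the lactone carbonyl; 4R,5S), via zinc enolate 2 (not isolated), via aldol 3 (not isolated)
Conditions: Cu(OTf)2 (2.5 mol %), chiral sulfonate-bearing imidazolinium salt (NHC precursor, 2.5 mol %, the enantiomer that gives 4R), Me2Zn, Et2O, −30 °C; HCHO (THF solution), −78 to 0 °C; aq NH4Cl; then PPTS, benzene, 60 °C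
Reagents that add atoms: dimethylzinc C[Zn]C; formaldehyde C=O
Why: Copper-catalysed enantioselective conjugate addition of a dialkylzinc to a cyclic γ-keto ester sets quaternary C4 under ligand control, the regiodefined enolate is taken on in an aldol reaction with formaldehyde at C5, and only the C5 epimer with C6 cis to the C19 ester can lactonise, so acid-mediated epimerisation α to the ketone should funnel the material into the cis-fused lactone.

Step 2
Reactants: 4 keto lactone
Product: 5 (3aS,7aR)-7a-methyl-4-methylidenehexahydro-2-benzofuran-1(3H)-one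
Conditions: Zn, CH2Br2, TiCl4, THF/CH2Cl2, 0 °C to rt
Reagents that add atoms: dibromomethane BrCBr
Why: The Takai–Lombardo methylenation is non-basic, so the β-acyloxy ketone should be neither eliminated nor epimerised at C5, and the lactone carbonyl is left alone.

Step 3
Reactants: 5 methylidene lactone (C19 carbonyl)
Product: 6 [(1R,2S)-1-methyl-3-methylidenecyclohexane-1,2-diyl]dimethanol
Conditions: LiAlH4, THF, 0 °C
Reagents that add atoms: none
Why: Hydride reduction of a lactone to the 1,4-diol touches neither the isolated alkene nor a stereocentre.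

Step 4
Reactants: 6 diol
Product: 8 (3aR,7aS)-3a-methyl-7-methylidenehexahydro-2-benzofuran-1(3H)-one (C6 is now the lactone carbonyl), via lactol 7 (not isolated)
Conditions: TEMPO (10 mol %), PhI(OAc)2 (2.5 equiv), CH2Cl2, rt
Reagents that add atoms: none
Why: Oxoammonium-mediated oxidative lactonisation of a 1,4-diol starts at the less hindered C6 carbinol (the C19 carbinol is neopentyl) and the lactol is oxidised further, so the carbonyl should end at C6 as in the target.

Step 5
Reactants: 8 methylidene lactone (C6 carbonyl)
Product: 9 spiro-methoxycyclopropane (C10 spiro, C9 bears OMe, C20 is CH2; 4R,5R,10S)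
Conditions: HC(OMe)3, Zn(Hg), ZnCl2 (cat.), Me3SiCl, Et2O, reflux
Reagents that add atoms: trimethyl orthoformate COC(OC)OC
Why: Simmons–Smith-type cyclopropanation with a zinc alkoxycarbenoid should take place on the convex face of the cis-fused bicycle (the side of H5 and the C18 methyl, away from the C5–C6 bond and C19), which places C9 trans to C6 and thereby fixes C10.

Step 6
Reactants: 9 spiro-methoxycyclopropane
Product: 10 (3aR,7S,7aR)-7-(iodomethyl)-3a-methyl-1-oxooctahydro-2-benzofuran-7-carbaldehyde
Conditions: NIS, MeCN/H2O (10:1), 0 °C, dark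
Reagents that add atoms: N-iodosuccinimide O=C1CCC(=O)N1I; water O
Why: In this electrophilic ring opening of a donor cyclopropane, iodonium attacks the unhindered C20 methylene, the C9–C20 bond breaks towards the oxocarbenium ion at C9 and water hydrolyses it; C10 is untouched, and the aldehyde has no α-hydrogen through which HI could be lost.

Step 7
Reactants: 11 ethyl 4-chloroacetoacetate; 12 2-(trimethylsilyl)ethanol
Product: 13 2-(trimethylsilyl)ethyl 4-chloro-3-oxobutanoate
Conditions: toluene, 110 °C, EtOH distilled off
Reagents that add atoms: none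
Why: Thermal transesterification of a β-keto ester (by way of the acylketene) needs no nucleophilic catalyst that the chloro ketone would alkylate.

Step 8
Reactants: 13 silylethyl chloroacetoacetate; 14 acrolein
Product: 16 2-(trimethylsilyl)ethyl (4R)-4-formyl-2-oxocyclopentane-1-carboxylate, via Michael adduct 15 (not isolated)
Conditions: (S)-α,α-diphenylprolinol trimethylsilyl ether (20 mol %), K2CO3, CHCl3, 4 °C, slow addition of 14
Reagents that add atoms: none
Why: In this iminium–enamine domino Michael addition/intramolecular α-alkylation of an enal with a 4-haloacetoacetate, C8 adds to C14, and the enamine then displaces chloride at C16 (5-exo-tet) from the face not shielded by the diarylsilyloxymethyl group, which sets C13.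

Step 9
Reactants: 16 formyl keto ester
Product: 18 2-(trimethylsilyl)ethyl (4R)-4-[(E)-2-nitroethenyl]-2-oxocyclopentane-1-carboxylate, via nitro alcohol 17 (not isolated)
Conditions: MeNO2, i-Pr2NEt (20 mol %), THF, 0 °C; then DCC, CuCl (10 mol %), Et2O, rt
Reagents that add atoms: nitromethane C[N+](=O)[O-]
Why: A Henry reaction with excess nitromethane followed by neutral carbodiimide dehydration avoids the bases that would epimerise C13 α to the aldehyde or γ to the nitroalkene.

Step 10
Reactants: 18 nitrovinyl keto ester
Product: 19 2-(trimethylsilyl)ethyl (4S)-4-(2-nitroethyl)-2-oxocyclopentane-1-carboxylate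
Conditions: Hantzsch ester, SiO2, toluene, 60 °C
Reagents that add atoms: none
Why: Conjugate transfer hydrogenation of a nitroalkene by a Hantzsch ester is neutral and chemoselective, so ketone, ester and C13 remain as they are (the descriptor changes only through priorities).

Step 11
Reactants: 10 iodo aldehyde; 19 nitro keto ester
Product: 20 β-nitro alcohol (C9–OH, C11–NO2; ring A part as in 10, ring D part as in 19)
Conditions: 1,1,3,3-tetramethylguanidine (2.2 equiv), THF (1 M), 0 °C; AcOH quench at 0 °C
Reagents that add atoms: none
Why: In this Henry reaction only the nitronate addition is productive, because the aldehyde cannot enolise, the aldol of the tertiary C8 carbon is reversible and the neopentyl iodide is inert; the new centres C9 and C11 are mixtures that step 13 erases.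

Step 12
Reactants: 20 β-nitro alcohol
Product: 21 β-nitro acetate (C9–OAc)
Conditions: Ac2O, Sc(OTf)3 (2 mol %), MeCN, −20 °C
Reagents that add atoms: acetic anhydride CC(=O)OC(C)=O
Why: Lewis acid-catalysed acetylation reaches the hindered carbinol without any base, so neither the retro-Henry reaction nor premature elimination should set in.

Step 13
Reactants: 21 β-nitro acetate
Product: 25 11-nitro-15-oxo-6,7-seco-ent-kaurane-6,19:7,20-diolide lacking C17 (4R,5R,8S,9S,10R,13S), via nitroalkene 22 (not isolated), via Michael adduct 23 (not isolated), via carboxylate 24 (not isolated)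
Conditions: TBAF (3 equiv), THF (0.01 M), 0 °C, then 55 °C
Reagents that add atoms: none
Why: Proposed new method: fluoride first acts as a base, E1cB loss of acetate gives the (E)-nitroalkene 22, the C8 enolate of the β-keto ester adds to C9 (23), and only then does the slower attack of fluoride on silicon free the C7 carboxylate 24, which displaces the C20 iodide; each event is known by itself (intramolecular nitro-Michael addition of β-keto esters, fluoride cleavage of 2-silylethyl esters, carboxylate alkylation), and the closest known type for the whole is the (3+3) annulation of 1,3-dicarbonyl C,O-bis-nucleophiles with nitroallyl acetates, here transposed to a β-keto carboxylate and to a bis-electrophile interrupted by quaternary C10. Ring C closes in the 6-(enolexo)-endo-trig mode and so completes the bicyclo[3.2.1]octane, and ring B closes in the 6-exo-tet mode. C8 is fixed by C13, because the three-atom tether C12–C11–C9 reaches C8 only on its own face of ring D; C9 is fixed by the alkene geometry, because with C10 cis to C12 the staggered chair-like transition state (C11 and its nitro group over ring D) puts C10 anti to C15 and H9 between C15 and C7, whereas the other C9 epimer needs a fully eclipsed boat; C11 is not controlled and is erased in step 16. The regioselectivity needed (attack at neopentyl C9, not at C11) is secured by the polarity of the nitroalkene. The order of events is secured by the rates, and it matters, because once C8 is a quaternary bridgehead the β-keto carboxylate cannot lose CO2 (the enolate would be a bridgehead alkene). The lactonisation is irreversible and drains the reversible Michael equilibrium, and the acetic acid released in the first event buffers the medium, which keeps C11 as the neutral nitro compound and leaves the carboxylate as the only good nucleophile for C20.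

Step 14
Reactants: 25 nitro keto dilactone
Product: 27 16-methylidene-15-ketone (enone; otherwise as 25), via Mannich base 26 (not isolated)
Conditions: CH2(NMe2)2, Ac2O, DMF, 95 °C
Reagents that add atoms: N,N,N',N'-tetramethylmethanediamine CN(C)CN(C)C
Why: In this Mannich methylenation C16 is the only enolisable position of the only ketone (C8 is quaternary), whereas a Mannich addition at hindered C11 is reversible and cannot eliminate, so the material should collect in the enone.

Step 15
Reactants: 27 enone
Product: 28 (15R)-allylic alcohol
Conditions: NaBH4, CeCl3·7H2O, MeOH, −78 °C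
Reagents that add atoms: none
Why: The Luche 1,2-reduction should deliver hydride to the exo face of ring D (the side of C7 and H13, away from the C9–C11–C12 bridge), which places the hydroxyl under that bridge as in the target and leaves nitro group and lactones alone.

Step 16
Reactants: 28 nitro allylic alcohol
Product: 29 (15R)-15-hydroxy-11-ketone
Conditions: TiCl3 (aq), NH4OAc, THF/H2O, rt
Reagents that add atoms: water O
Why: The reductive Nef reaction with buffered trivalent titanium turns the secondary nitro group into the ketone near neutral pH, so the allylic alcohol, the alkene, both lactones and the now epimerisable C9 should be spared.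

Step 17
Reactants: 29 hydroxy ketone
Product: 30 guidongnin (4R,5R,8S,9S,10R,11R,13S,15R)
Conditions: Me4NBH(OAc)3, MeCN/AcOH (1:1), −20 °C to rt
Reagents that add atoms: none
Why: In this hydroxyl-directed (Evans–Saksena) reduction the boron bound to the C15 hydroxyl should hand its hydride to the face of C11 that looks at the C15–C16 bridge, which gives the equatorial (11R) alcohol that an external hydride would not favour.

Compound list
1 | methyl 3-oxocyclohex-1-ene-1-carboxylate | COC(=O)C1=CC(=O)CCC1 | starting material
2 | methylzinc enolate of methyl (1R)-1-methyl-3-oxocyclohexane-1-carboxylate | COC(=O)[C@]1(C)CCCC(O[Zn]C)=C1 | intermediate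
3 | methyl (1R)-2-(hydroxymethyl)-1-methyl-3-oxocyclohexane-1-carboxylate | COC(=O)[C@]1(C)CCCC(=O)C1CO | intermediate
4 | (3aS,7aR)-7a-methylhexahydro-2-benzofuran-1,4-dione | O=C1CCC[C@@]2(C)C(=O)OC[C@H]21 | intermediate
5 | (3aS,7aR)-7a-methyl-4-methylidenehexahydro-2-benzofuran-1(3H)-one | C=C1CCC[C@@]2(C)C(=O)OC[C@H]21 | intermediate
6 | [(1R,2S)-1-methyl-3-methylidenecyclohexane-1,2-diyl]dimethanol | C=C1CCC[C@@](C)(CO)[C@H]1CO | intermediate
7 | lactol of 8 (C6 hemiacetal) | C=C1CCC[C@@]2(C)COC(O)[C@H]21 | intermediate
8 | (3aR,7aS)-3a-methyl-7-methylidenehexahydro-2-benzofuran-1(3H)-one | C=C1CCC[C@@]2(C)COC(=O)[C@H]21 | intermediate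
9 | spiro-methoxycyclopropane of 8 (C9–C10–C20 ring) | COC1C[C@]12CCC[C@@]3(C)COC(=O)[C@H]32 | intermediate
10 | (3aR,7S,7aR)-7-(iodomethyl)-3a-methyl-1-oxooctahydro-2-benzofuran-7-carbaldehyde | O=C[C@@]1(CCC[C@@]2(C)COC(=O)[C@H]21)CI | intermediate
11 | ethyl 4-chloroacetoacetate | CCOC(=O)CC(=O)CCl | starting material
12 | 2-(trimethylsilyl)ethanol | C[Si](C)(C)CCO | starting material
13 | 2-(trimethylsilyl)ethyl 4-chloro-3-oxobutanoate | C[Si](C)(C)CCOC(=O)CC(=O)CCl | intermediate
14 | acrolein | C=CC=O | starting material
15 | 2-(trimethylsilyl)ethyl 2-(chloroacetyl)-5-oxopentanoate | O=CCCC(C(=O)CCl)C(=O)OCC[Si](C)(C)C | intermediate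
16 | 2-(trimethylsilyl)ethyl (4R)-4-formyl-2-oxocyclopentane-1-carboxylate | O=C1C[C@H](C=O)CC1C(=O)OCC[Si](C)(C)C | intermediate
17 | 2-(trimethylsilyl)ethyl (4R)-4-(1-hydroxy-2-nitroethyl)-2-oxocyclopentane-1-carboxylate | O=C1C[C@H](C(O)C[N+](=O)[O-])CC1C(=O)OCC[Si](C)(C)C | intermediate
18 | 2-(trimethylsilyl)ethyl (4R)-4-[(E)-2-nitroethenyl]-2-oxocyclopentane-1-carboxylate | O=C1C[C@H](/C=C/[N+](=O)[O-])CC1C(=O)OCC[Si](C)(C)C | intermediate
19 | 2-(trimethylsilyl)ethyl (4S)-4-(2-nitroethyl)-2-oxocyclopentane-1-carboxylate | O=C1C[C@H](CC[N+](=O)[O-])CC1C(=O)OCC[Si](C)(C)C | intermediate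
20 | β-nitro alcohol from 10 and 19 (C9–OH, C11–NO2) | O=C1C[C@H](CC([N+](=O)[O-])C(O)[C@@]2(CCC[C@@]3(C)COC(=O)[C@H]32)CI)CC1C(=O)OCC[Si](C)(C)C | intermediate
21 | β-nitro acetate (C9–OAc) | O=C1C[C@H](CC([N+](=O)[O-])C(OC(C)=O)[C@@]2(CCC[C@@]3(C)COC(=O)[C@H]32)CI)CC1C(=O)OCC[Si](C)(C)C | intermediate
22 | (E)-nitroalkene C9=C11 (C10 cis to C12) | O=C1C[C@H](C/C([N+](=O)[O-])=C\[C@@]2(CCC[C@@]3(C)COC(=O)[C@H]32)CI)CC1C(=O)OCC[Si](C)(C)C | intermediate
23 | bicyclo[3.2.1]octanone Michael adduct (C8–C9 formed, silylethyl ester, C20–I) | C1[C@@H]2CC([N+](=O)[O-])[C@@H]([C@@]3(CCC[C@@]4(C)COC(=O)[C@H]43)CI)[C@](C2)(C(=O)OCC[Si](C)(C)C)C1=O | intermediate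
24 | tetrabutylammonium C7 carboxylate of 23 | CCCC[N+](CCCC)(CCCC)CCCC.C1[C@@H]2CC([N+](=O)[O-])[C@@H]([C@@]3(CCC[C@@]4(C)COC(=O)[C@H]43)CI)[C@](C2)(C(=O)[O-])C1=O | intermediate
25 | 11-nitro-15-oxo-6,7-seco-ent-kaurane-6,19:7,20-diolide lacking C17 | C1[C@@H]2CC([N+](=O)[O-])[C@H]3[C@@]4(CCC[C@@]5(C)COC(=O)[C@H]54)COC(=O)[C@]3(C2)C1=O | intermediate
26 | 16-(dimethylaminomethyl) derivative of 25 | CN(C)CC1[C@@H]2CC([N+](=O)[O-])[C@H]3[C@@]4(CCC[C@@]5(C)COC(=O)[C@H]54)COC(=O)[C@]3(C2)C1=O | intermediate
27 | 11-nitro-15-oxo-6,7-seco-ent-kaur-16-ene-6,19:7,20-diolide | C=C1[C@@H]2CC([N+](=O)[O-])[C@H]3[C@@]4(CCC[C@@]5(C)COC(=O)[C@H]54)COC(=O)[C@]3(C2)C1=O | intermediate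
28 | (15R)-15-hydroxy-11-nitro-6,7-seco-ent-kaur-16-ene-6,19:7,20-diolide | C=C1[C@@H]2CC([N+](=O)[O-])[C@H]3[C@@]4(CCC[C@@]5(C)COC(=O)[C@H]54)COC(=O)[C@]3(C2)[C@@H]1O | intermediate
29 | (15R)-15-hydroxy-11-oxo-6,7-seco-ent-kaur-16-ene-6,19:7,20-diolide | C=C1[C@@H]2CC(=O)[C@H]3[C@@]4(CCC[C@@]5(C)COC(=O)[C@H]54)COC(=O)[C@]3(C2)[C@@H]1O | intermediate
30 | guidongnin | C=C1[C@@H]2C[C@@H](O)[C@H]3[C@@]4(CCC[C@@]5(C)COC(=O)[C@H]54)COC(=O)[C@]3(C2)[C@@H]1O | target

Total step count: 17. Longest linear sequence: 13 (steps 1 to 6 and 11 to 17).

Steps most likely to fail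

**Step 13.** The Michael addition joins a centre that becomes quaternary to a neopentyl carbon and may stall. The silyl ester may also be cleaved first, with loss of CO2, or the nitronate oxygen may capture C20. The fallback sets out from 21 and comes back at 25. It separates the events and makes the C–O bond by halophilic activation instead of displacement by a free carboxylate. Compound 21 is treated with Et3N in CH2Cl2 and 23 is now isolated, which also allows equilibration of the Michael step. TFA in CH2Cl2 then cleaves the silylethyl ester to the iodo acid F1. Ag2O in MeCN at 60 °C closes ring B through the silver carboxylate to give 25.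

**Step 11.** The β-keto ester holds most of the base, the hindered adduct may revert (retro-Henry reaction), and the γ-iodo alkoxide may fragment. The fallback sets out from 10 and 19 and comes back at 22. It uses a nitro-Mannich reaction in place of the Henry reaction. Compound 10 with TsNH2 and Ti(OEt)4 in CH2Cl2 gives the N-tosyl imine F2, a far better electrophile. Compound 19 adds to it with i-Pr2NEt to give the β-nitro sulfonamide F3, which carries no alkoxide. Under the conditions of step 13, F3 loses the sulfonamide by E1cB to give 22, so step 12 is no longer needed.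

**Step 17.** The ketone may be held back as its hemiketal with the C15 hydroxyl, or the facial selectivity may be poor. The fallback sets out from 29 and comes back at 30. It replaces directed hydride delivery by single-electron reduction under thermodynamic control. SmI2 (2.5 equiv) with a few equivalents of H2O in THF at 0 °C should reduce the ketone through the ketyl to the equatorial alcohol well before either lactone reacts.

Further compounds
F1 | step 13 | iodo acid (free C7 acid of 23) | C1[C@@H]2CC([N+](=O)[O-])[C@@H]([C@@]3(CCC[C@@]4(C)COC(=O)[C@H]43)CI)[C@](C2)(C(=O)O)C1=O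
F2 | step 11 | N-tosyl imine of 10 | Cc1ccc(cc1)S(=O)(=O)/N=C/[C@@]1(CCC[C@@]2(C)COC(=O)[C@H]21)CI
F3 | step 11 | β-nitro sulfonamide from F2 and 19 | O=C1C[C@H](CC([N+](=O)[O-])C(NS(=O)(=O)c2ccc(C)cc2)[C@@]2(CCC[C@@]3(C)COC(=O)[C@H]32)CI)CC1C(=O)OCC[Si](C)(C)C
F0 | step 17 | none | none
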